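Follow the dissolved target through this flask, not the solid.

    starting material ⇌ target (K1 = 1.70, k1 = 0.0407 s⁻¹)
    starting material ⇌ isomer of the product (K2 = 2.9, k2 = 0.0182 s⁻¹)
    target ⇌ isomer of the product (k3 = 0.00274 s⁻¹)
    crystals ⇌ target, rate k4*(cs4 - [target]) while solid is left; crystals form when [target] > cs4 (cs4 = 3.7 mM, k4 = 6.49 s⁻¹)
    solid substrate ⇌ starting material, rate k5*(cs5 - [starting material]) while solid is left; crystals form when [starting material] > cs5 (cs5 = 47 mM, k5 = 0.260 s⁻¹)
    target → over-reaction product (k6 = 0.0943 s⁻¹)

solid substrate 49 mM; time 80 s

- what is said of target includes crystals
- crystals, solid substrate is a solid; its amount is given per volume of the solution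
- at the start none of the solid substrate is in solution
- run time (flask): 80 s

1. target and crystals together at 80 s, in percent of the solid substrate charged
2. concentration of target in solution at 8.0 s, in percent of saturation
3. the change that raises the amount of target and crystals together at 80 s, in percent of the solid substrate charged most ("none" if none brings more than 2 percentage points) (dawn / midnight / noon / spring / none)
4. amount of target and crystals together at 80 s, in percent of the solid substrate charged, after spring

- dawn: doubling the solubility in step 5, all else as stated
- midnight: doubling the dissolution coefficient of step 4, all else as stated
- noon: doubling the solubility in step 4, all else as stated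
- spring: doubling the dissolution coefficient of step 5, all else as stated

The solid substrate dissolves with a lifetime of 3.85 s, shorter than the 17.0 s that starting material lasts against its two exits. While solid remains, we therefore treat [starting material] as one rise with rate constant 0.319 s⁻¹ towards 38.3 mM, which gives 35.3 mM at 8.0 s. Target is then being made at 1.44 mM s⁻¹, so within seconds it passes its solubility of 3.7 mM and crystals form. Their exchange lifetime of 0.154 s is far shorter than the 7.4 s half-life of dissolved target by over-reaction. While crystals stand, [target] therefore rests close to solubility in a pseudo-steady state, with its excess, of either sign, equal to the net inflow divided by the crystal coefficient. We reckon 104% of saturation at 8.0 s.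

Now count lifetimes. Dissolved target lasts 10.6 s against over-reaction, and the run holds 7.54 such lifetimes, with the pool near 3.7 mM while crystals stand, fed first by starting material and later by the crystals. We call this constant loss the saturation drain, the solubility times the over-reaction rate constant: 0.349 mM s⁻¹. It is zero-order in the charge. Over 80 s it takes 57.0% of this flask's charge. The branch share of starting material towards the isomer, 30.9%, we set aside as never reaching target. That leaves 12.1%, or 5.95 mM, above solubility, so crystals should last the run. Doubling the solubility doubles the drain to 114% of the charge, and the crystal coefficient does not enter the drain. Doubling the dissolution coefficient of the solid brings the start forward by 1.92 s, costing 1.4 percentage points. So we choose none, and 10.8% after spring.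

The forecast gives 13.5%, 104%, none and 12.5%, above our two yields, reasoning that “the fast crystallisation pins dissolved target just above” saturation.

The simulation gives 13.7%, 104%, none and 13.3%. In this flask, over-reaction product stands at 54.7% at 80.0 s, against the 57.0% reckoned from the drain. In the neighbouring flask charged with 200 mM, the same drain over the same time is 14.0% of the charge, and that flask ends with 14.0% as over-reaction product. Crystals still stand there at 42.5%, and target and crystals together reach 44.5%.

(The rate constants were set for the occasion, and the outcome is calculated.)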